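**Retrosynthetic overview**
- Feature: the furan ring of the 2-arylbenzofuran (O1', C2', C3', C3a', C7a') is the pyranone ring of a flavanone (O1, C2, C3, C4a, C8a) minus its carbonyl carbon C4. The aryl–C2' bond sits at chromene C5, between the C6 prenyl group and the C4=C3 vinyl arm. That site is poor for a biaryl coupling but can be reached as an aldol C=C.
- Cathafuran C ⇐ MOM removal ⇐ protodecarboxylation, saponification and dehydrogenation of a 2-aryl-2,3-dihydrobenzofuran-3-carboxylate ⇐ photochemical Wolff ring contraction of a 3-diazoflavanone.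
- 3-Diazoflavanone ⇐ detrifluoroacetylative diazo transfer ⇐ flavanone ⇐ oxa-Michael closure of a 2'-hydroxychalcone ⇐ Claisen–Schmidt condensation of a chromene-5-carbaldehyde with 2,4-dihydroxyacetophenone 4-MOM ether.
- Chromene-5-carbaldehyde ⇐ methyl 3,5-dihydroxybenzoate by differentiation of the two oxygens, 2,6-dibromination, twofold Stille prenylation, selenoetherification/selenoxide elimination, and ester-to-aldehyde redox.
- Ring order: both benzene rings are bought. The 2H-pyran is formed in step 6 and the pyranone in step 11; contraction to the dihydrofuran follows in step 13 and aromatisation to the furan in step 14.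

Key step: step 13

Remark on the chemistry: the target has no stereocentre and no stereogenic double bond, so it is achiral and there is no enantiomer to select. The sp3 centres that appear on the way are carried as racemates or mixtures, and all are erased by step 14.

**Step 1**
Reactants: 1 methyl 3,5-dihydroxybenzoate
Product: 2 methyl 3-hydroxy-5-(methoxymethoxy)benzoate
Conditions: MOMCl (1.0 equiv), K2CO3, acetone, 0 °C → rt
Reagents that add atoms: chloromethyl methyl ether, COCCl
Why: Williamson-type MOM ether formation; one equivalent of MOMCl on two equivalent phenols should give a statistical but easily separated mixture, and the symmetry is broken here, on the cheapest material, so that every later step is selective.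

**Step 2**
Reactants: 2 methyl 3-hydroxy-5-(methoxymethoxy)benzoate
Product: 3 methyl 3-[(tert-butyldimethylsilyl)oxy]-5-(methoxymethoxy)benzoate
Conditions: TBSCl, imidazole, DMF, rt
Reagents that add atoms: tert-butyldimethylsilyl chloride, CC(C)(C)[Si](C)(C)Cl
Why: Standard imidazole-promoted silylation of a phenol; the TBS ether marks the oxygen that becomes O1 of the chromene and keeps the resorcinol-diether directing pattern for step 3.

**Step 3**
Reactants: 3 methyl 3-[(tert-butyldimethylsilyl)oxy]-5-(methoxymethoxy)benzoate
Product: 4 methyl 2,6-dibromo-3-[(tert-butyldimethylsilyl)oxy]-5-(methoxymethoxy)benzoate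
Conditions: NBS (2.1 equiv), MeCN, 0 °C → rt, dark
Reagents that add atoms: N-bromosuccinimide, O=C1CCC(=O)N1Br
Why: Electrophilic aromatic bromination of a resorcinol diether, in which each bromine should enter para to one oxygen and ortho to the other (C2 and C6, as known for 3,5-dialkoxybenzoates), while C4 between OTBS and OMOM reacts last.

**Step 4**
Reactants: 4 methyl 2,6-dibromo-3-[(tert-butyldimethylsilyl)oxy]-5-(methoxymethoxy)benzoate; 5 tributyl(3-methylbut-2-en-1-yl)stannane
Product: 6 methyl 3-[(tert-butyldimethylsilyl)oxy]-5-(methoxymethoxy)-2,6-bis(3-methylbut-2-en-1-yl)benzoate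
Conditions: 5 (2.5 equiv), Pd(PPh3)4 (10 mol %), toluene, 110 °C
Reagents that add atoms: none
Why: Twofold Migita–Kosugi–Stille allyl–aryl coupling, tolerant of ester, MOM and silyl ether; the ortho ester assists oxidative addition at both hindered C–Br bonds, and reductive elimination at the unsubstituted CH2 terminus should give the linear prenyl groups.

**Step 5**
Reactants: 6 methyl 3-[(tert-butyldimethylsilyl)oxy]-5-(methoxymethoxy)-2,6-bis(3-methylbut-2-en-1-yl)benzoate
Product: 7 methyl 3-hydroxy-5-(methoxymethoxy)-2,6-bis(3-methylbut-2-en-1-yl)benzoate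
Conditions: TBAF, AcOH (1.1 equiv each), THF, 0 °C
Reagents that add atoms: none
Why: Fluoride-induced cleavage of the aryl silyl ether, buffered with acetic acid so that the phenoxide is protonated at once and the ester, MOM ether and both alkenes stay untouched.

**Step 6**
Reactants: 7 methyl 3-hydroxy-5-(methoxymethoxy)-2,6-bis(3-methylbut-2-en-1-yl)benzoate
Product: 10 methyl 7-(methoxymethoxy)-2,2-dimethyl-6-(3-methylbut-2-en-1-yl)-2H-chromene-5-carboxylate, via racemic methyl 7-(methoxymethoxy)-2,2-dimethyl-6-(3-methylbut-2-en-1-yl)-3-(phenylselanyl)chromane-5-carboxylate 8 (not isolated), via the corresponding 3-(phenylseleninyl)chromane (selenoxide) 9 (not isolated)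
Conditions: N-(phenylselanyl)phthalimide (1.1 equiv), CSA (10 mol %), CH2Cl2, 0 °C; then pyridine, 30% aq H2O2, 0 °C → rt
Reagents that add atoms: N-(phenylselanyl)phthalimide, O=C1N([Se]c2ccccc2)C(=O)c2ccccc12 (PhSe in 8 and 9 only); hydrogen peroxide, OO (O on Se in 9 only)
Why: Phenylselenoetherification followed by selenoxide syn-elimination, the established o-prenylphenol → 2,2-dimethyl-2H-chromene sequence: seleniranium formation is reversible at both prenyl groups but only the one ortho to the free OH is trapped (6-endo, Markovnikov attack of O on the CMe2 terminus), the racemic C3 centre of 8 vanishes on elimination towards C4, and a hydride-abstracting oxidant such as DDQ is avoided because the free OH is also para to the second prenyl group and would open a p-quinone methide channel.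

**Step 7**
Reactants: 10 methyl 7-(methoxymethoxy)-2,2-dimethyl-6-(3-methylbut-2-en-1-yl)-2H-chromene-5-carboxylate
Product: 11 [7-(methoxymethoxy)-2,2-dimethyl-6-(3-methylbut-2-en-1-yl)-2H-chromen-5-yl]methanol
Conditions: LiAlH4, THF, 0 °C → rt; Fieser work-up
Reagents that add atoms: none
Why: Hydride reduction of the di-ortho-substituted benzoate, slow but unproblematic with small, strong LiAlH4, which leaves the alkenes and the acetal alone.

**Step 8**
Reactants: 11 [7-(methoxymethoxy)-2,2-dimethyl-6-(3-methylbut-2-en-1-yl)-2H-chromen-5-yl]methanol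
Product: 12 7-(methoxymethoxy)-2,2-dimethyl-6-(3-methylbut-2-en-1-yl)-2H-chromene-5-carbaldehyde
Conditions: activated MnO2, CH2Cl2, rt
Reagents that add atoms: none
Why: Heterogeneous MnO2 oxidation, selective for the electron-rich benzylic alcohol and stopping at the aldehyde.

**Step 9**
Reactants: 13 2,4-dihydroxyacetophenone
Product: 14 1-[2-hydroxy-4-(methoxymethoxy)phenyl]ethanone
Conditions: MOMCl (1.1 equiv), K2CO3, acetone, rt
Reagents that add atoms: chloromethyl methyl ether, COCCl
Why: Chemoselective MOM ether formation: the 2-OH is locked in a hydrogen bond to the ketone, so the free and more acidic 4-OH is alkylated.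

**Step 10**
Reactants: 12 7-(methoxymethoxy)-2,2-dimethyl-6-(3-methylbut-2-en-1-yl)-2H-chromene-5-carbaldehyde; 14 1-[2-hydroxy-4-(methoxymethoxy)phenyl]ethanone
Product: 15 (E)-1-[2-hydroxy-4-(methoxymethoxy)phenyl]-3-[7-(methoxymethoxy)-2,2-dimethyl-6-(3-methylbut-2-en-1-yl)-2H-chromen-5-yl]prop-2-en-1-one
Conditions: KOH, EtOH/H2O, rt → 50 °C
Reagents that add atoms: none
Why: Claisen–Schmidt condensation: the non-enolisable aldehyde 12 can only act as acceptor, E1cB dehydration gives the (E)-enone, and the sp2 carbonyl carbon at hindered chromene C5 is far easier to reach than a metal centre in a biaryl coupling.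

**Step 11**
Reactants: 15 the (E)-2'-hydroxychalcone
Product: 16 racemic 7-(methoxymethoxy)-2-[7-(methoxymethoxy)-2,2-dimethyl-6-(3-methylbut-2-en-1-yl)-2H-chromen-5-yl]chroman-4-one
Conditions: NaOAc, EtOH, reflux; unreacted 15 recycled
Reagents that add atoms: none
Why: Base-mediated chalcone–flavanone isomerisation (6-endo-trig intramolecular oxa-Michael addition); the twisted di-ortho-substituted aryl group leaves the chalcone little conjugation to lose, so the equilibrium should lie towards 16, whose C2 centre forms as a racemate and is erased in step 14.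

**Step 12**
Reactants: 16 the racemic flavanone
Product: 18 racemic 3-diazo-7-(methoxymethoxy)-2-[7-(methoxymethoxy)-2,2-dimethyl-6-(3-methylbut-2-en-1-yl)-2H-chromen-5-yl]chroman-4-one, via the 3-(trifluoroacetyl)flavanone 17 (not isolated)
Conditions: LiHMDS, THF, −78 °C; CF3CO2CH2CF3, −78 °C; cold 0.5 M HCl quench; crude, then p-ABSA, Et3N, H2O (1 equiv), MeCN, rt, dark
Reagents that add atoms: 2,2,2-trifluoroethyl trifluoroacetate, O=C(OCC(F)(F)F)C(F)(F)F (CF3CO in 17 only); 4-acetamidobenzenesulfonyl azide, CC(=O)Nc1ccc(cc1)S(=O)(=O)N=[N+]=[N-] (N2 in 18)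
Why: Danheiser detrifluoroacetylative diazo transfer (Regitz type): kinetic lithium enolate formation and C-trifluoroacetylation at −78 °C keep retro-oxa-Michael opening slow, and the activated 1,3-dicarbonyl 17 then takes up N2 from the sulfonyl azide with loss of the trifluoroacetyl group as the N-acylsulfonamide.

**Step 13**
Reactants: 18 the racemic 3-diazoflavanone
Product: 20 methyl 6-(methoxymethoxy)-2-[7-(methoxymethoxy)-2,2-dimethyl-6-(3-methylbut-2-en-1-yl)-2H-chromen-5-yl]-2,3-dihydrobenzofuran-3-carboxylate (racemic, cis/trans mixture), via the ketene [6-(methoxymethoxy)-2-aryl-benzofuran-3(2H)-ylidene]methanone 19 (not isolated)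
Conditions: hν (405 nm LED), degassed MeOH (0.01 M), 15 °C
Reagents that add atoms: methanol, CO
Why: Excitation of the n→π* tail of the α-diazo ketone, the only chromophore of 18 that reaches 400 nm, expels N2 while the C4–C4a bond, held antiperiplanar to the C3–N bond by the s-Z geometry that the ring enforces, migrates to C3 and gives ketene 19, to which methanol adds before the enol tautomerises to ester 20. This is the photochemical Wolff ring contraction known for benzo-fused cyclic α-diazo aryl ketones such as 2-diazo-1-tetralones and 2-diazo-1-indanones. The five-membered ring O1'–C2'–C3'–C3a'–C7a' is closed not by an exo or endo attack but by a 1,2-shift inside the six-membered ring: the C3'–C3a' bond (old C3–C4a) forms as C4–C4a breaks, and old C4 becomes the exocyclic ester carbon. C2' is carried over from racemic 18, and the new centre C3' is set by protonation of the ester enol, expected from the face away from the C2' aryl group (cis ester first, epimerisable to trans); no control is needed because step 14 flattens both centres. Migration must beat the 1,2-shift of H-2 (flavone), O–H insertion into methanol and electrocyclic opening of the 2H-chromene: the concerted path from the locked s-Z conformer avoids a free carbene, the migrating carbon C4a is made electron-rich by the para OMOM group, and 405 nm light lies beyond the absorption of the chromene and of product 20. Neat methanol should capture the ketene faster than it can add [2+2] to the neighbouring prenyl or chromene double bond.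

**Step 14**
Reactants: 20 the methyl 2-aryl-2,3-dihydrobenzofuran-3-carboxylate
Product: 23 methyl 6-(methoxymethoxy)-2-[7-(methoxymethoxy)-2,2-dimethyl-6-(3-methylbut-2-en-1-yl)-2H-chromen-5-yl]benzofuran-3-carboxylate, via the racemic 3-(phenylselanyl) ester 21 (not isolated), via the 3-(phenylseleninyl) ester (selenoxide) 22 (not isolated)
Conditions: LiHMDS, THF, −78 °C; PhSeBr, −78 °C; sat. NH4Cl; crude in CH2Cl2, pyridine, 30% aq H2O2, 0 °C → rt
Reagents that add atoms: benzeneselenenyl bromide, Br[Se]c1ccccc1 (PhSe in 21 and 22 only); hydrogen peroxide, OO (O on Se in 22 only)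
Why: Reich–Sharpless ester dehydrogenation: the benzylic ester enolate is selenenylated on the face away from the C2' aryl group, which places Se syn to H-2' as the selenoxide syn-elimination requires, and aromatisation to the furan drives the elimination and removes both stereocentres.

**Step 15**
Reactants: 23 the methyl benzofuran-3-carboxylate
Product: 24 6-(methoxymethoxy)-2-[7-(methoxymethoxy)-2,2-dimethyl-6-(3-methylbut-2-en-1-yl)-2H-chromen-5-yl]benzofuran-3-carboxylic acid
Conditions: KOH, THF/MeOH/H2O, 60 °C; then cold dilute HCl to pH 4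
Reagents that add atoms: potassium hydroxide, [K+].[OH-] (its oxygen ends in the carboxyl group)
Why: Saponification (BAc2) of the now aromatic, base-stable benzofuran ester, for which the retro-oxa-Michael path of the dihydro series no longer exists.

**Step 16**
Reactants: 24 the benzofuran-3-carboxylic acid
Product: 25 6-(methoxymethoxy)-2-[7-(methoxymethoxy)-2,2-dimethyl-6-(3-methylbut-2-en-1-yl)-2H-chromen-5-yl]benzofuran
Conditions: Cu2O (10 mol %), 1,10-phenanthroline (20 mol %), NMP/quinoline 3:1, 170 °C
Reagents that add atoms: none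
Why: Copper-catalysed protodecarboxylation of a heteroaromatic carboxylic acid (the modern form of the Cu/quinoline method), helped by relief of strain between the carboxyl group and the twisted C2' aryl group; MOM ethers, prenyl group and chromene tolerate the hot, non-acidic medium.

**Step 17**
Reactants: 25 the bis-MOM ether of cathafuran C
Product: 26 cathafuran C
Conditions: p-TsOH·H2O (20 mol %), MeOH, 40 °C, stopped at full conversion
Reagents that add atoms: none
Why: Acid-catalysed transacetalisation of the two aryl MOM ethers to dimethoxymethane, run with a catalytic sulfonic acid at mild temperature so that neither the o-prenylphenol closes to a chroman nor the chromene adds methanol.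

**Compound list**
1 | methyl 3,5-dihydroxybenzoate | COC(=O)c1cc(O)cc(O)c1 | starting material
2 | methyl 3-hydroxy-5-(methoxymethoxy)benzoate | COCOc1cc(O)cc(C(=O)OC)c1 | intermediate
3 | methyl 3-[(tert-butyldimethylsilyl)oxy]-5-(methoxymethoxy)benzoate | COCOc1cc(O[Si](C)(C)C(C)(C)C)cc(C(=O)OC)c1 | intermediate
4 | methyl 2,6-dibromo-3-[(tert-butyldimethylsilyl)oxy]-5-(methoxymethoxy)benzoate | COCOc1cc(O[Si](C)(C)C(C)(C)C)c(Br)c(C(=O)OC)c1Br | intermediate
5 | tributyl(3-methylbut-2-en-1-yl)stannane | CCCC[Sn](CCCC)(CCCC)CC=C(C)C | starting material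
6 | methyl 3-[(tert-butyldimethylsilyl)oxy]-5-(methoxymethoxy)-2,6-bis(3-methylbut-2-en-1-yl)benzoate | COCOc1cc(O[Si](C)(C)C(C)(C)C)c(CC=C(C)C)c(C(=O)OC)c1CC=C(C)C | intermediate
7 | methyl 3-hydroxy-5-(methoxymethoxy)-2,6-bis(3-methylbut-2-en-1-yl)benzoate | COCOc1cc(O)c(CC=C(C)C)c(C(=O)OC)c1CC=C(C)C | intermediate
8 | methyl 7-(methoxymethoxy)-2,2-dimethyl-6-(3-methylbut-2-en-1-yl)-3-(phenylselanyl)chromane-5-carboxylate (racemic) | COCOc1cc2OC(C)(C)C([Se]c3ccccc3)Cc2c(C(=O)OC)c1CC=C(C)C | intermediate
9 | methyl 7-(methoxymethoxy)-2,2-dimethyl-6-(3-methylbut-2-en-1-yl)-3-(phenylseleninyl)chromane-5-carboxylate (mixture of stereoisomers) | COCOc1cc2OC(C)(C)C([Se](=O)c3ccccc3)Cc2c(C(=O)OC)c1CC=C(C)C | intermediate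
10 | methyl 7-(methoxymethoxy)-2,2-dimethyl-6-(3-methylbut-2-en-1-yl)-2H-chromene-5-carboxylate | COCOc1cc2OC(C)(C)C=Cc2c(C(=O)OC)c1CC=C(C)C | intermediate
11 | [7-(methoxymethoxy)-2,2-dimethyl-6-(3-methylbut-2-en-1-yl)-2H-chromen-5-yl]methanol | COCOc1cc2OC(C)(C)C=Cc2c(CO)c1CC=C(C)C | intermediate
12 | 7-(methoxymethoxy)-2,2-dimethyl-6-(3-methylbut-2-en-1-yl)-2H-chromene-5-carbaldehyde | COCOc1cc2OC(C)(C)C=Cc2c(C=O)c1CC=C(C)C | intermediate
13 | 2,4-dihydroxyacetophenone | CC(=O)c1ccc(O)cc1O | starting material
14 | 1-[2-hydroxy-4-(methoxymethoxy)phenyl]ethanone | CC(=O)c1ccc(OCOC)cc1O | intermediate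
15 | (E)-1-[2-hydroxy-4-(methoxymethoxy)phenyl]-3-[7-(methoxymethoxy)-2,2-dimethyl-6-(3-methylbut-2-en-1-yl)-2H-chromen-5-yl]prop-2-en-1-one | COCOc1ccc(c(O)c1)C(=O)/C=C/c1c(CC=C(C)C)c(OCOC)cc2OC(C)(C)C=Cc12 | intermediate
16 | 7-(methoxymethoxy)-2-[7-(methoxymethoxy)-2,2-dimethyl-6-(3-methylbut-2-en-1-yl)-2H-chromen-5-yl]chroman-4-one (racemic) | O=C1CC(c3c(CC=C(C)C)c(OCOC)cc4OC(C)(C)C=Cc34)Oc2cc(OCOC)ccc12 | intermediate
17 | 3-(trifluoroacetyl) derivative of 16 (racemic, keto/enol mixture) | O=C1C(C(=O)C(F)(F)F)C(c3c(CC=C(C)C)c(OCOC)cc4OC(C)(C)C=Cc34)Oc2cc(OCOC)ccc12 | intermediate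
18 | 3-diazo-7-(methoxymethoxy)-2-[7-(methoxymethoxy)-2,2-dimethyl-6-(3-methylbut-2-en-1-yl)-2H-chromen-5-yl]chroman-4-one (racemic) | O=C1C(=[N+]=[N-])C(c3c(CC=C(C)C)c(OCOC)cc4OC(C)(C)C=Cc34)Oc2cc(OCOC)ccc12 | intermediate
19 | {6-(methoxymethoxy)-2-[7-(methoxymethoxy)-2,2-dimethyl-6-(3-methylbut-2-en-1-yl)-2H-chromen-5-yl]benzofuran-3(2H)-ylidene}methanone (ketene, racemic) | O=C=C1C(c3c(CC=C(C)C)c(OCOC)cc4OC(C)(C)C=Cc34)Oc2cc(OCOC)ccc12 | intermediate
20 | methyl 6-(methoxymethoxy)-2-[7-(methoxymethoxy)-2,2-dimethyl-6-(3-methylbut-2-en-1-yl)-2H-chromen-5-yl]-2,3-dihydrobenzofuran-3-carboxylate (racemic, cis/trans mixture) | COC(=O)C1C(c3c(CC=C(C)C)c(OCOC)cc4OC(C)(C)C=Cc34)Oc2cc(OCOC)ccc12 | intermediate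
21 | 3-(phenylselanyl) derivative of 20 (racemic, PhSe expected anti to the aryl group) | COC(=O)C1([Se]c5ccccc5)C(c3c(CC=C(C)C)c(OCOC)cc4OC(C)(C)C=Cc34)Oc2cc(OCOC)ccc12 | intermediate
22 | 3-(phenylseleninyl) derivative of 20 (mixture of stereoisomers) | COC(=O)C1([Se](=O)c5ccccc5)C(c3c(CC=C(C)C)c(OCOC)cc4OC(C)(C)C=Cc34)Oc2cc(OCOC)ccc12 | intermediate
23 | methyl 6-(methoxymethoxy)-2-[7-(methoxymethoxy)-2,2-dimethyl-6-(3-methylbut-2-en-1-yl)-2H-chromen-5-yl]benzofuran-3-carboxylate | COC(=O)c1c(-c3c(CC=C(C)C)c(OCOC)cc4OC(C)(C)C=Cc34)oc2cc(OCOC)ccc12 | intermediate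
24 | 6-(methoxymethoxy)-2-[7-(methoxymethoxy)-2,2-dimethyl-6-(3-methylbut-2-en-1-yl)-2H-chromen-5-yl]benzofuran-3-carboxylic acid | OC(=O)c1c(-c3c(CC=C(C)C)c(OCOC)cc4OC(C)(C)C=Cc34)oc2cc(OCOC)ccc12 | intermediate
25 | 6-(methoxymethoxy)-2-[7-(methoxymethoxy)-2,2-dimethyl-6-(3-methylbut-2-en-1-yl)-2H-chromen-5-yl]benzofuran | COCOc1ccc2cc(-c3c(CC=C(C)C)c(OCOC)cc4OC(C)(C)C=Cc34)oc2c1 | intermediate
26 | cathafuran C (achiral) | CC(C)=CCc1c(O)cc2c(c1-c1cc3ccc(O)cc3o1)C=CC(C)(C)O2 | target

**Step count**
Total: 17 steps. Longest linear sequence: 16 steps (steps 1–8 and 10–17). Step 9 is the one-step side branch.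

**Steps most likely to fail**

1. **Step 13 (Wolff ring contraction).**
 - Risk: N2 may be lost to a free singlet carbene. A 1,2-shift of H-2 would then dehydrogenate the ring towards the flavone, or methanol would insert into the carbene instead of the ring contracting. Stray short-wavelength light could also open the 2H-chromene electrocyclically, and the opened form would add methanol.
 - Fallback: the same C4a → C3 shift is triggered oxidatively, without a diazo compound. It sets out from flavanone 16, which is treated with PhI(OAc)2 (1 equiv) and catalytic H2SO4 in trimethyl orthoformate at 0 °C → rt. This is the hypervalent-iodine ring contraction known for flavanones. The enol ether is attacked by I(III) at C3 and C4 is ketalised. C4a then migrates as PhI leaves, and the dimethoxycarbenium ion collapses to the methyl ester.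
 - The fallback comes back to the route at 20 and makes no compound outside the list (F0).

2. **Step 12 (diazo transfer).**
 - Risk: the aryloxide may be lost by β-elimination from the lithium enolate or from the enolate of 17 (retro-oxa-Michael ring opening). C-acylation next to the crowded C2 may also be slow.
 - Fallback: C3 is activated without a strong base. It sets out from 16, which is heated with tert-butoxybis(dimethylamino)methane in toluene at 80 °C. Any ring opening under these conditions is reversible, and only the closed flavanone can condense. This gives the enaminone 3-[(dimethylamino)methylidene]-7-(methoxymethoxy)-2-arylchroman-4-one F1.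
 - Diazo transfer to the enaminone with p-ABSA in MeCN at rt (cycloaddition, then cycloreversion with loss of the N-sulfonylformamidine) comes back to the route at 18.

3. **Step 14 (dehydrogenation).**
 - Risk: the ester enolate may open by E1cB loss of the aryloxide, and selenenylation at the congested C3' may be slow. The selenium electrophile may add to the prenyl or chromene double bonds, or perseleninic acid may epoxidise them.
 - Fallback: the carboxyl carbon is removed and the double bond made in one oxidative step, with no enolate. It sets out from 20. Me3SnOH in 1,2-dichloroethane at 80 °C cleaves the methyl ester without enolisation and gives 6-(methoxymethoxy)-2-aryl-2,3-dihydrobenzofuran-3-carboxylic acid F2.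
 - Kochi oxidative decarboxylation follows (Pb(OAc)4, catalytic Cu(OAc)2, pyridine, benzene, 80 °C). It generates the C3' p-alkoxybenzyl radical, which Cu(II) oxidises to the cation, and loss of H-2' aromatises the ring.
 - The fallback comes back to the route at 25 and skips 21–24.

**Further compounds**
F0 | step 13 | none | none
F1 | step 12 | 3-[(dimethylamino)methylidene]-7-(methoxymethoxy)-2-[7-(methoxymethoxy)-2,2-dimethyl-6-(3-methylbut-2-en-1-yl)-2H-chromen-5-yl]chroman-4-one (racemic, C=C geometry immaterial) | CN(C)C=C1C(c3c(CC=C(C)C)c(OCOC)cc4OC(C)(C)C=Cc34)Oc2cc(OCOC)ccc2C1=O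
F2 | step 14 | 6-(methoxymethoxy)-2-[7-(methoxymethoxy)-2,2-dimethyl-6-(3-methylbut-2-en-1-yl)-2H-chromen-5-yl]-2,3-dihydrobenzofuran-3-carboxylic acid (racemic, cis/trans mixture) | OC(=O)C1C(c3c(CC=C(C)C)c(OCOC)cc4OC(C)(C)C=Cc34)Oc2cc(OCOC)ccc12
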